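**Plan**

- Retrosynthesis: first remove the two O-methyl groups (to dihydroxyquinone 16). Then cut the quinone ring at C3–C4 and C5–C6 (ring numbering: C1 =O, C2 OMe, C3 indol-3-yl, C4 =O, C5 OMe, C6 the 2,7-disubstituted indol-3-yl). C4/C5 become dimethyl oxalate; C3–C2–C1–C6 with both indoles become a 1,4-di(indol-3-yl)butane-2,3-dione, carried as its silyl enol ether 12.
- Next cut 12 at the enol C=C (Horner–Wadsworth–Emmons: aldehyde 11 + ketophosphonate 10) and 10 at its ketone (ester 7 + phosphonate 9). Ester 7 comes from 7-bromoindole by C3–H alkylation, C2 reverse prenylation and C7 Stille prenylation.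
- Forward order: both indole rings are bought; the chain is joined as indolylacetate 7, then ketophosphonate 10, then enone 12. The quinone ring is the only ring made and is made last (step 7), followed by O-methylation.
- Enabling feature: each indolyl-bearing ring carbon (C3, C6) lies between two oxygen-bearing carbons, so the quinone ring is the bis-enol of a cyclohexane-1,2,4,5-tetraone. C3 and C6 are therefore alpha-carbons of a 1,2-dione (nucleophilic CH2) and C4/C5 an oxalyl unit (double electrophile). A double Claisen [4+2] annulation closes the ring while both aryl–quinone bonds, the crowded one included, already exist as indole C3–CH2 bonds.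
- Stereochemistry: the target has no stereocentre and no stereogenic double bond; the enol ether geometry of 12 and the stereocentres of 4, 10 and 15 are erased.

Key step: step 7

Remark: the four ring oxygens of 16 are interchanged by tautomerism, so the para-quinone dimethyl ether is one compound whichever oxygen pair is methylated; 6, 8, 11 and 13 are taken as purchasable.

**Route**

Step 1
Reactants: 1 7-bromo-1H-indole; 2 ethyl diazoacetate
Product: 3 ethyl 2-(7-bromo-1H-indol-3-yl)acetate
Conditions: Cu(OTf)2 (5 mol %), CH2Cl2, rt, slow addition of 2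
Reagents that add atoms: none
Why: The copper carbenoid formed from 2 (divalent copper triflate as precatalyst) should be attacked by C-3, the most nucleophilic position of the unprotected indole, and proton transfer restores the aromatic ring, a carbenoid C3–H functionalisation known for NH-indoles and diazoacetates.

Step 2
Reactants: 3 ethyl 2-(7-bromo-1H-indol-3-yl)acetate
Product: 5 ethyl 2-[7-bromo-2-(2-methylbut-3-en-2-yl)-1H-indol-3-yl]acetate, via 3-chloroindolenine 4 (not isolated)
Conditions: t-BuOCl, Et3N, THF, -78 °C; then B-prenyl-9-BBN (from 9-BBN + 3-methylbuta-1,2-diene, THF), -78 °C to rt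
Reagents that add atoms: B-(3-methylbut-2-en-1-yl)-9-borabicyclo[3.3.1]nonane, CC(C)=CCB1C2CCCC1CCC2; tert-butyl hypochlorite, CC(C)(C)OCl (its chlorine stays only in 4)
Why: C-3 chlorination gives chloroindolenine 4, whose C=N bond is allylborated through a six-membered transition state with allylic transposition so that the tertiary carbon is attached to C-2, and loss of HCl re-aromatises; this reverse prenylation needs a 3-alkyl group and a free N–H, both present, while ester and aryl bromide are inert.

Step 3
Reactants: 5 ethyl 2-[7-bromo-2-(2-methylbut-3-en-2-yl)-1H-indol-3-yl]acetate; 6 tributyl(3-methylbut-2-en-1-yl)stannane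
Product: 7 ethyl 2-[2-(2-methylbut-3-en-2-yl)-7-(3-methylbut-2-en-1-yl)-1H-indol-3-yl]acetate
Conditions: Pd(PPh3)4 (5 mol %), DMF, 90 °C
Reagents that add atoms: none
Why: Stille coupling at the C-7 bromide (oxidative addition to zerovalent palladium, transmetalation, reductive elimination at the less substituted allyl terminus) should give the linear prenyl group; ester, N–H and the 1,1-dimethylallyl group are tolerated.

Step 4
Reactants: 8 diethyl (hydroxymethyl)phosphonate
Product: 9 diethyl ({[tert-butyl(dimethyl)silyl]oxy}methyl)phosphonate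
Conditions: TBSCl, imidazole, CH2Cl2, rt
Reagents that add atoms: tert-butyldimethylsilyl chloride, CC(C)(C)[Si](C)(C)Cl
Why: Routine O-silylation of a primary alcohol, giving the phosphonate that carries the future enol oxygen in a form removable by methoxide.

Step 5
Reactants: 7 ethyl 2-[2-(2-methylbut-3-en-2-yl)-7-(3-methylbut-2-en-1-yl)-1H-indol-3-yl]acetate; 9 diethyl ({[tert-butyl(dimethyl)silyl]oxy}methyl)phosphonate
Product: 10 diethyl {1-{[tert-butyl(dimethyl)silyl]oxy}-3-[2-(2-methylbut-3-en-2-yl)-7-(3-methylbut-2-en-1-yl)-1H-indol-3-yl]-2-oxopropyl}phosphonate (racemic)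
Conditions: 9 (3.3 equiv), LiN(i-Pr)2 (LDA, 3.3 equiv), THF, -78 °C; then 7, -78 to -30 °C; aq. NH4Cl
Reagents that add atoms: none
Why: Claisen-type C-acylation of the phosphonate-stabilised carbanion by the ethyl ester; the excess anion covers the indole N–H and the acidic product, and the low temperature should favour acyl substitution over ester enolisation.

Step 6
Reactants: 10 the ketophosphonate of step 5; 11 tert-butyl 3-formyl-1H-indole-1-carboxylate
Product: 12 tert-butyl 3-[(1Z)-2-{[tert-butyl(dimethyl)silyl]oxy}-4-[2-(2-methylbut-3-en-2-yl)-7-(3-methylbut-2-en-1-yl)-1H-indol-3-yl]-3-oxobut-1-en-1-yl]-1H-indole-1-carboxylate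
Conditions: LiCl, DBU, MeCN, 0 °C to rt
Reagents that add atoms: none
Why: Horner–Wadsworth–Emmons olefination, in which the lithium-chelated beta-ketophosphonate anion is the only carbanion that reacts irreversibly with the aldehyde; it should give the silyl enol ether of the 1,2-dione (Z expected, geometry of no consequence).

Step 7
Reactants: 12 the silyl enol ether enone of step 6; 13 dimethyl oxalate
Product: 16 2,5-dihydroxy-3-(1H-indol-3-yl)-6-[2-(2-methylbut-3-en-2-yl)-7-(3-methylbut-2-en-1-yl)-1H-indol-3-yl]cyclohexa-2,5-diene-1,4-dione, via diketone 14 (not isolated), via triketo ester 15 (not isolated)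
Conditions: NaOMe (6 equiv), 13 (3 equiv), degassed MeOH–THF, 0 to 60 °C; then 1 M aq. HCl, 0 °C
Reagents that add atoms: none
Why: Methoxide removes the enol silyl group and the N-Boc group of 12, so diketone 14 is released as its enolate only in the presence of the electrophile; crossed Claisen acylation of its less hindered methylene (beside the unsubstituted indole) by 13 gives triketo ester 15, and the enolate of the second methylene (beside the 2-tert-alkylindole) then attacks the remaining ester carbonyl in a Dieckmann-type closure, the resulting cyclohexane-1,2,4,5-tetraone appearing as its bis-enol, the 2,5-dihydroxy-1,4-benzoquinone 16. The closest known reaction type is the double Claisen condensation of 1,3-diarylacetones with dialkyl oxalates to 3,5-diarylcyclopentane-1,2,4-triones, here applied to the 1,2-diketone homologue. The one ring formed, the quinone ring, closes by a 6-(enolendo)-exo-trig acyl substitution, so the bond to the most crowded carbon is made intramolecularly. No stereocentre is created, because the two transient sp3 ring carbons are enolised in the product. The step needs C- rather than O-acylation and six-ring acyl substitution rather than five-ring aldol closure onto the ketone of 15; the substrate should secure this because lactone and aldol adducts can revert under methoxide whereas 16 is drained off as its doubly deprotonated vinylogous carboxylate, and because both methylenes are activated alike (each benzylic to an indole and alpha to the 1,2-dione) either order of acylation converges on the same ring.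

Step 8
Reactants: 16 the dihydroxyquinone of step 7
Product: 17 3-(1H-indol-3-yl)-2,5-dimethoxy-6-[2-(2-methylbut-3-en-2-yl)-7-(3-methylbut-2-en-1-yl)-1H-indol-3-yl]cyclohexa-2,5-diene-1,4-dione (target)
Conditions: TMSCHN2 (3 equiv), MeOH–CH2Cl2 (1:4), 0 °C to rt; AcOH quench
Reagents that add atoms: (trimethylsilyl)diazomethane, C[Si](C)(C)C=[N+]=[N-]
Why: The two vinylogous-acid hydroxyls, far more acidic than the indole N–H groups, protonate the diazoalkane and should be O-methylated to the 2,5-dimethoxy-1,4-benzoquinone; the fully substituted quinone, the N–H groups and the alkenes are not expected to react.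

**Compound list**

1 | 7-bromo-1H-indole | Brc1cccc2cc[nH]c12 | starting material
2 | ethyl diazoacetate | CCOC(=O)C=[N+]=[N-] | starting material
3 | ethyl 2-(7-bromo-1H-indol-3-yl)acetate | CCOC(=O)Cc1c[nH]c2c(Br)cccc12 | intermediate
4 | ethyl 2-(7-bromo-3-chloro-3H-indol-3-yl)acetate (racemic, not isolated) | CCOC(=O)CC1(Cl)C=Nc2c(Br)cccc21 | intermediate
5 | ethyl 2-[7-bromo-2-(2-methylbut-3-en-2-yl)-1H-indol-3-yl]acetate | CCOC(=O)Cc1c(C(C)(C)C=C)[nH]c2c(Br)cccc12 | intermediate
6 | tributyl(3-methylbut-2-en-1-yl)stannane | CCCC[Sn](CCCC)(CCCC)CC=C(C)C | starting material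
7 | ethyl 2-[2-(2-methylbut-3-en-2-yl)-7-(3-methylbut-2-en-1-yl)-1H-indol-3-yl]acetate | CCOC(=O)Cc1c(C(C)(C)C=C)[nH]c2c(CC=C(C)C)cccc12 | intermediate
8 | diethyl (hydroxymethyl)phosphonate | CCOP(=O)(CO)OCC | starting material
9 | diethyl ({[tert-butyl(dimethyl)silyl]oxy}methyl)phosphonate | CCOP(=O)(CO[Si](C)(C)C(C)(C)C)OCC | intermediate
10 | diethyl {1-{[tert-butyl(dimethyl)silyl]oxy}-3-[2-(2-methylbut-3-en-2-yl)-7-(3-methylbut-2-en-1-yl)-1H-indol-3-yl]-2-oxopropyl}phosphonate (racemic) | CCOP(=O)(OCC)C(O[Si](C)(C)C(C)(C)C)C(=O)Cc1c(C(C)(C)C=C)[nH]c2c(CC=C(C)C)cccc12 | intermediate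
11 | tert-butyl 3-formyl-1H-indole-1-carboxylate | CC(C)(C)OC(=O)n1cc(C=O)c2ccccc21 | starting material
12 | tert-butyl 3-[(1Z)-2-{[tert-butyl(dimethyl)silyl]oxy}-4-[2-(2-methylbut-3-en-2-yl)-7-(3-methylbut-2-en-1-yl)-1H-indol-3-yl]-3-oxobut-1-en-1-yl]-1H-indole-1-carboxylate | CC(C)(C)OC(=O)n1cc(/C=C(\O[Si](C)(C)C(C)(C)C)C(=O)Cc2c(C(C)(C)C=C)[nH]c3c(CC=C(C)C)cccc23)c2ccccc21 | intermediate
13 | dimethyl oxalate | COC(=O)C(=O)OC | starting material
14 | 1-(1H-indol-3-yl)-4-[2-(2-methylbut-3-en-2-yl)-7-(3-methylbut-2-en-1-yl)-1H-indol-3-yl]butane-2,3-dione (not isolated) | O=C(Cc1c[nH]c2ccccc12)C(=O)Cc1c(C(C)(C)C=C)[nH]c2c(CC=C(C)C)cccc12 | intermediate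
15 | methyl 3-(1H-indol-3-yl)-6-[2-(2-methylbut-3-en-2-yl)-7-(3-methylbut-2-en-1-yl)-1H-indol-3-yl]-2,4,5-trioxohexanoate (racemic, keto form drawn, not isolated) | COC(=O)C(=O)C(c1c[nH]c2ccccc12)C(=O)C(=O)Cc1c(C(C)(C)C=C)[nH]c2c(CC=C(C)C)cccc12 | intermediate
16 | 2,5-dihydroxy-3-(1H-indol-3-yl)-6-[2-(2-methylbut-3-en-2-yl)-7-(3-methylbut-2-en-1-yl)-1H-indol-3-yl]cyclohexa-2,5-diene-1,4-dione | C=CC(C)(C)c1[nH]c2c(CC=C(C)C)cccc2c1C1=C(O)C(=O)C(c2c[nH]c3ccccc23)=C(O)C1=O | intermediate
17 | 3-(1H-indol-3-yl)-2,5-dimethoxy-6-[2-(2-methylbut-3-en-2-yl)-7-(3-methylbut-2-en-1-yl)-1H-indol-3-yl]cyclohexa-2,5-diene-1,4-dione | C=CC(C)(C)c1[nH]c2c(CC=C(C)C)cccc2c1C1=C(OC)C(=O)C(c2c[nH]c3ccccc23)=C(OC)C1=O | target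

**Step count and risks**

Total step count: 8. Longest linear sequence: 7 steps (steps 1, 2, 3, 5, 6, 7, 8 from compound 1).

Steps most likely to fail:

Step 7. The mono-acylated intermediate may be diverted into five-ring aldol closure followed by dehydration, or the released diketone enolate may self-condense or be oxidised before it is acylated. Fallback, setting out from 1 (with 6) and coming back at 16: the quinone ring is bought and the indoles are attached to it. Compound 1 is coupled with 6 under the conditions of step 3 to give 7-(3-methylbut-2-en-1-yl)-1H-indole F1. Chlorination with NCS gives 3-chloro-7-(3-methylbut-2-en-1-yl)-1H-indole F2, which with B-prenyl-9-BBN and Et3N should give 2-(2-methylbut-3-en-2-yl)-7-(3-methylbut-2-en-1-yl)-1H-indole F3. Separately, commercial indole is added to commercial 2,5-dichloro-1,4-benzoquinone (HCl, THF; then DDQ) to give 2,5-dichloro-3-(1H-indol-3-yl)cyclohexa-2,5-diene-1,4-dione F4. Acid-promoted conjugate addition of F3 to F4 and re-oxidation with DDQ should give 2,5-dichloro-3-(1H-indol-3-yl)-6-[2-(2-methylbut-3-en-2-yl)-7-(3-methylbut-2-en-1-yl)-1H-indol-3-yl]cyclohexa-2,5-diene-1,4-dione F5. NaOH in aqueous MeOH then replaces both chlorides by hydroxyl and returns to 16.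

Step 5. Proton transfer from the arylacetate ester (enolisation) or silyl migration in the lithiated phosphonate may outpace acyl substitution. Fallback, setting out from 7 and 11 and coming back at 12 (it also bypasses step 6): the ketone is made by acylating the arylacetic acid instead of the phosphonate. Aldehyde 11 is olefinated with methyl 2-{[tert-butyl(dimethyl)silyl]oxy}-2-(dimethoxyphosphoryl)acetate (LiN(SiMe3)2, THF) to give tert-butyl 3-[(1Z)-2-{[tert-butyl(dimethyl)silyl]oxy}-3-methoxy-3-oxoprop-1-en-1-yl]-1H-indole-1-carboxylate F6. Ester 7 is saponified (LiOH, THF–H2O) to 2-[2-(2-methylbut-3-en-2-yl)-7-(3-methylbut-2-en-1-yl)-1H-indol-3-yl]acetic acid F7. The magnesium enediolate of F7 (t-BuMgCl, THF) is acylated by F6 in an Ivanov-type Claisen condensation to give (4Z)-5-[1-(tert-butoxycarbonyl)-1H-indol-3-yl]-4-{[tert-butyl(dimethyl)silyl]oxy}-2-[2-(2-methylbut-3-en-2-yl)-7-(3-methylbut-2-en-1-yl)-1H-indol-3-yl]-3-oxopent-4-enoic acid F8, which should lose carbon dioxide on mildly acidic work-up to give 12.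

Step 3. Allyl transfer with transposition may give the branched 1,1-dimethylallyl isomer, or transmetalation next to the free N–H may be slow. Fallback, setting out from 5 and coming back at 7: the polarity of the partners is reversed. Miyaura borylation of 5 (B2pin2, Pd(dppf)Cl2, KOAc, dioxane, 90 °C) gives ethyl 2-[2-(2-methylbut-3-en-2-yl)-7-(4,4,5,5-tetramethyl-1,3,2-dioxaborolan-2-yl)-1H-indol-3-yl]acetate F9. Coupling of F9 with 1-bromo-3-methylbut-2-ene (Pd(PPh3)4, K2CO3, THF–H2O, 60 °C) delivers the aryl group to the less substituted terminus of the prenyl palladium intermediate and returns to 7.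

**Further compounds**

F1 | step 7 | 7-(3-methylbut-2-en-1-yl)-1H-indole | CC(C)=CCc1cccc2cc[nH]c12
F2 | step 7 | 3-chloro-7-(3-methylbut-2-en-1-yl)-1H-indole | CC(C)=CCc1cccc2c(Cl)c[nH]c12
F3 | step 7 | 2-(2-methylbut-3-en-2-yl)-7-(3-methylbut-2-en-1-yl)-1H-indole | C=CC(C)(C)c1cc2cccc(CC=C(C)C)c2[nH]1
F4 | step 7 | 2,5-dichloro-3-(1H-indol-3-yl)cyclohexa-2,5-diene-1,4-dione | O=C1C=C(Cl)C(=O)C(c2c[nH]c3ccccc23)=C1Cl
F5 | step 7 | 2,5-dichloro-3-(1H-indol-3-yl)-6-[2-(2-methylbut-3-en-2-yl)-7-(3-methylbut-2-en-1-yl)-1H-indol-3-yl]cyclohexa-2,5-diene-1,4-dione | C=CC(C)(C)c1[nH]c2c(CC=C(C)C)cccc2c1C1=C(Cl)C(=O)C(c2c[nH]c3ccccc23)=C(Cl)C1=O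
F6 | step 5 | tert-butyl 3-[(1Z)-2-{[tert-butyl(dimethyl)silyl]oxy}-3-methoxy-3-oxoprop-1-en-1-yl]-1H-indole-1-carboxylate | CC(C)(C)OC(=O)n1cc(/C=C(\O[Si](C)(C)C(C)(C)C)C(=O)OC)c2ccccc21
F7 | step 5 | 2-[2-(2-methylbut-3-en-2-yl)-7-(3-methylbut-2-en-1-yl)-1H-indol-3-yl]acetic acid | OC(=O)Cc1c(C(C)(C)C=C)[nH]c2c(CC=C(C)C)cccc12
F8 | step 5 | (4Z)-5-[1-(tert-butoxycarbonyl)-1H-indol-3-yl]-4-{[tert-butyl(dimethyl)silyl]oxy}-2-[2-(2-methylbut-3-en-2-yl)-7-(3-methylbut-2-en-1-yl)-1H-indol-3-yl]-3-oxopent-4-enoic acid (racemic) | CC(C)(C)OC(=O)n1cc(/C=C(\O[Si](C)(C)C(C)(C)C)C(=O)C(C(=O)O)c2c(C(C)(C)C=C)[nH]c3c(CC=C(C)C)cccc23)c2ccccc21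
F9 | step 3 | ethyl 2-[2-(2-methylbut-3-en-2-yl)-7-(4,4,5,5-tetramethyl-1,3,2-dioxaborolan-2-yl)-1H-indol-3-yl]acetate | CCOC(=O)Cc1c(C(C)(C)C=C)[nH]c2c(B3OC(C)(C)C(C)(C)O3)cccc12
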